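**Assumption:** (+)-costunolide, isolated in bulk from costus root oil and sold as a pure compound, is taken as the cheap commercial starting material, so this is a semisynthesis from that natural product. Germacrane numbering is used: C6 = lactone O–CH, C7 = ring-fusion CH, C8 = CH–OAc, C1/C10 = oxirane carbons, C14 = CH2 on C10, C15 = carbon on C4. "Ring-cis/ring-trans" says whether the two ring carbons on a ring alkene are cis or trans. None of the steps has been run on these substrates; steps 1–3 and 5 rest on close analogies, step 4 is new.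

## Retrosynthetic overview

1. Target 8 ⇐ 7 by acetylation of the 14-hydroxyl.
2. 7 ⇐ 5 by the key C8–O bond: 14-hydroxyl-directed δ-C–H acetoxylation (alkoxy radical, 1,5-hydrogen shift, copper–acetate capture), which sets C8.
3. 5 ⇐ 3 ⇐ 2: C15–H → CHO by Riley oxidation (turns the 4,5-alkene ring-cis); oxirane by Sharpless epoxidation (sets C1 and C10).
4. 2 ⇐ 1: C14–H hydroxylation of (+)-costunolide with trans → cis isomerisation of the 1(10)-alkene.
5. Ring order: the ten-membered carbocycle and the trans-fused α-methylene lactone (C6, C7) come with 1; the oxirane is the only ring formed (step 2).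

## Route

**Step 1**
Reactants: 1 (+)-costunolide
Product: 2 14-hydroxy-1(10)-ring-cis-costunolide
Conditions: SeO2 (0.3 equiv), t-BuOOH (3 equiv, in decane), CH2Cl2, 0 °C → rt
Reagents that add atoms: tert-butyl hydroperoxide, CC(C)(C)OO (terminal source of the new oxygen, passed on through the catalyst selenium dioxide, O=[Se]=O)
Why: Catalytic Riley allylic oxidation (ene reaction, then [2,3]-sigmatropic shift) attacks the electron-richer 1(10)-alkene rather than the 4,5-alkene, which is deactivated by the allylic lactone oxygen, and the [2,3] shift places the new CH2OH trans to C2, so the alkene becomes ring-cis as in the known conversion of parthenolide into melampomagnolide B; no stereocentre is formed.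

**Step 2**
Reactants: 2 14-hydroxy-1(10)-ring-cis-costunolide
Product: 3 (1R,10R)-1,10-epoxy-14-hydroxygermacra-4,11(13)-dien-12,6α-olide
Conditions: Ti(OiPr)4 (10 mol%), D-(−)-diethyl tartrate (12 mol%), t-BuOOH (1.5 equiv), 4 Å MS, CH2Cl2, −20 °C
Reagents that add atoms: tert-butyl hydroperoxide, CC(C)(C)OO
Why: Sharpless asymmetric epoxidation of a primary allylic alcohol whose far substituent (C2) is trans to CH2OH, in which the Ti(OiPr)4–tartrate catalyst binds O-14 and delivers oxygen under reagent control; since L-(+)-tartrate gives (2S,3S)-epoxy alcohols from this substrate class, D-(−)-tartrate gives the (2R,3R)-type product, which is (1R,10R) here, and the 4,5- and 11(13)-alkenes are not allylic alcohols and stay untouched.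

**Step 3**
Reactants: 3 (1R,10R)-1,10-epoxy-14-hydroxygermacra-4,11(13)-dien-12,6α-olide
Product: 5 (1R,10R)-1,10-epoxy-14-hydroxy-15-oxogermacra-4,11(13)-dien-12,6α-olide, via 15-hydroxy epoxy alcohol 4 (not isolated)
Conditions: SeO2 (2 equiv), pyridine (1 equiv), 1,4-dioxane, 75 °C
Reagents that add atoms: selenium dioxide, O=[Se]=O
Why: Stoichiometric Riley oxidation, in which C15 is the only allylic methyl left, the ene/[2,3] sequence gives allylic alcohol 4 with the oxygenated carbon trans to C6 (ring-cis alkene), and SeO2 oxidises this allylic alcohol on to the enal while the non-allylic 14-OH is left alone, in analogy to the known oxidation of prenyl acetate to (E)-4-acetoxy-2-methylbut-2-enal; no stereocentre is formed.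

**Step 4**
Reactants: 5 (1R,10R)-1,10-epoxy-14-hydroxy-15-oxogermacra-4,11(13)-dien-12,6α-olide
Product: 7 8α-acetoxy-(1R,10R)-1,10-epoxy-14-hydroxy-15-oxogermacra-4,11(13)-dien-12,6α-olide, via alkoxyiodane 6 (not isolated)
Conditions: PhI(OAc)2 (1.5 equiv), Cu(MeCN)4PF6 (10 mol%), 4,4′-di-tert-butyl-2,2′-bipyridine (12 mol%), AcOH (2 equiv), PhCF3 (0.02 M), 450 nm LEDs, 10 °C
Reagents that add atoms: (diacetoxyiodo)benzene, CC(=O)OI(OC(C)=O)c1ccccc1
Why: Proposed new method: hydroxyl-directed δ-C(sp3)–H acetoxylation, in which ligand exchange gives alkoxyiodane 6, its O–I bond is cleaved by monovalent copper (or by 450 nm light) to the 14-alkoxy radical, this radical can reach only H-8 by a six-membered 1,5-hydrogen shift (C2 is trans to C14 across the rigid oxirane and β-scission would give a strained oxiranyl radical), the C8 radical is trapped by bipyridine-ligated divalent copper acetate held on the α-face by the free 14-OH (six-membered Cu–O14–C14–C10–C9–C8 chelate, the β-face being screened by the C7–C11 bond), and C–O reductive elimination from the trivalent alkylcopper acetate forms the C8–OAc bond as 8α (8S) and returns monovalent copper; the closest known reactions are the Suárez hypoiodite 1,5-hydrogen-transfer functionalisation of alcohols (which gives cyclic ethers) and the Kharasch–Sosnovsky copper-catalysed acyloxylation, joined here so that PhI(OAc)2 is both oxidant and acetate source.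

**Step 5**
Reactants: 7 8α-acetoxy-(1R,10R)-1,10-epoxy-14-hydroxy-15-oxogermacra-4,11(13)-dien-12,6α-olide
Product: 8 CNP0211286.1
Conditions: Ac2O, pyridine, DMAP (cat.), CH2Cl2, 0 °C → rt
Reagents that add atoms: acetic anhydride, CC(=O)OC(C)=O
Why: DMAP-catalysed O-acylation of the remaining primary alcohol, which touches no stereocentre and is tolerated by the oxirane, the enal and the α-methylene lactone.

## Compound list

1 | (+)-costunolide, germacra-1(10),4,11(13)-trien-12,6α-olide (6R,7S; both ring alkenes ring-trans) | C=C1C(=O)O[C@@H]2/C=C(\C)CC/C=C(\C)CC[C@@H]12 | starting material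
2 | 14-hydroxy-1(10)-ring-cis-costunolide (C2 and C9 cis on C1=C10, CH2OH cis to H-1; 4,5-alkene ring-trans; 6R,7S) | C=C1C(=O)O[C@@H]2/C=C(\C)CC/C=C(/CO)CC[C@@H]12 | intermediate
3 | (1R,10R)-1,10-epoxy-14-hydroxygermacra-4,11(13)-dien-12,6α-olide (cis-oxirane, C14 cis to H-1; 6R,7S) | C=C1C(=O)O[C@@H]2/C=C(\C)CC[C@H]3O[C@@]3(CO)CC[C@@H]12 | intermediate
4 | (1R,10R)-1,10-epoxy-14,15-dihydroxygermacra-4,11(13)-dien-12,6α-olide (C15 trans to C6, 4,5-alkene ring-cis; forms in the flask in step 3) | C=C1C(=O)O[C@@H]2/C=C(/CO)CC[C@H]3O[C@@]3(CO)CC[C@@H]12 | intermediate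
5 | (1R,10R)-1,10-epoxy-14-hydroxy-15-oxogermacra-4,11(13)-dien-12,6α-olide (CHO trans to C6) | C=C1C(=O)O[C@@H]2/C=C(/C=O)CC[C@H]3O[C@@]3(CO)CC[C@@H]12 | intermediate
6 | 14-O-[acetoxy(phenyl)-λ3-iodanyl] derivative of 5 (forms in the flask in step 4) | C=C1C(=O)O[C@@H]2/C=C(/C=O)CC[C@H]3O[C@@]3(COI(OC(C)=O)c4ccccc4)CC[C@@H]12 | intermediate
7 | 8α-acetoxy-(1R,10R)-1,10-epoxy-14-hydroxy-15-oxogermacra-4,11(13)-dien-12,6α-olide (6R,7R,8S) | C=C1C(=O)O[C@@H]2/C=C(/C=O)CC[C@H]3O[C@@]3(CO)C[C@H](OC(C)=O)[C@@H]12 | intermediate
8 | CNP0211286.1, 8α,14-diacetoxy-(1R,10R)-1,10-epoxy-15-oxogermacra-4,11(13)-dien-12,6α-olide (1R,6R,7R,8S,10R) | C=C1C(=O)O[C@@H]2/C=C(/C=O)CC[C@H]3O[C@@]3(COC(C)=O)C[C@H](OC(C)=O)[C@@H]12 | target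

## Step count and risks

Total step count: 5. Longest linear sequence: 5 steps (1 → 2 → 3 → 5 → 7 → 8).

**Step 4 (the proposed new reaction).** It may instead close the C8 radical onto O-14 to give the 8,14-cyclic ether, lose a β-hydride from the alkylcopper to give a 7(8)- or 8(9)-alkene, abstract H-7 by a 1,6-shift, or give both C8 epimers. The fallback uses known chemistry, sets out from 5 and comes back to the route at 8. Compound 5 is treated with NOCl in pyridine at −20 °C to give the 14-nitrite ester F1. Barton nitrite photolysis under oxygen (365 nm, O2-saturated benzene; the known variant in which the translocated carbon radical is trapped by O2 and NO to give a nitrate ester) gives the 14-hydroxy 8-nitrate F2. This trapping is not directed, so C8 epimers are expected and the 8α isomer is separated by chromatography. Zn dust in aqueous NH4Cl/THF cleaves the nitrate to the 8α,14-diol F3. Ac2O, pyridine and DMAP then acetylate both hydroxyls to give 8.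

**Step 3.** Hot selenious acid may open the oxirane, and the 4,5-alkene is deactivated by the allylic lactone oxygen, so the ene step may be sluggish or unselective. The fallback sets out from 2 and comes back at 5; it moves the C15 oxidation ahead of the epoxidation and then tells the two oxygenated carbons apart by chemoselectivity. Compound 2 is heated with SeO2 (3 equiv) in dioxane at 75 °C to give the 14,15-dialdehyde F4 (C15 is oxidised and the allylic 14-alcohol is oxidised as well). Luche reduction (NaBH4, CeCl3·7H2O, MeOH, −78 °C) gives the 14,15-diol F5. Sharpless epoxidation with D-(−)-diethyl tartrate and 1.0 equiv of t-BuOOH takes the electron-richer 1(10)-allylic alcohol first and gives 4, now isolated. MnO2 in CH2Cl2 oxidises only the remaining allylic 15-OH and gives 5.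

**Step 2.** The Lewis-acidic titanium catalyst may trigger transannular opening of the new epoxy alcohol by the 4,5-alkene, or the reagent-controlled face may be mismatched with the ring conformation and react slowly. The fallback sets out from 2 and comes back at 3. It replaces hydroxyl-directed metal-peroxide delivery by an undirected chiral dioxirane: Shi epoxidation with the D-fructose-derived ketone (30 mol%), KHSO5, K2CO3 buffer, MeCN–dimethoxymethane–water, 0 °C. By the spiro transition-state model this ketone gives the same 1R,10R sense as D-(−)-tartrate, and the electron-poor 4,5- and 11(13)-alkenes react much more slowly. It makes no new compound (F0).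

## Further compounds

F1 | step 4 | 14-O-nitrite ester of 5 | C=C1C(=O)O[C@@H]2/C=C(/C=O)CC[C@H]3O[C@@]3(CON=O)CC[C@@H]12
F2 | step 4 | (1R,10R)-1,10-epoxy-14-hydroxy-8α-nitrooxy-15-oxogermacra-4,11(13)-dien-12,6α-olide | C=C1C(=O)O[C@@H]2/C=C(/C=O)CC[C@H]3O[C@@]3(CO)C[C@H](O[N+](=O)[O-])[C@@H]12
F3 | step 4 | (1R,10R)-1,10-epoxy-8α,14-dihydroxy-15-oxogermacra-4,11(13)-dien-12,6α-olide | C=C1C(=O)O[C@@H]2/C=C(/C=O)CC[C@H]3O[C@@]3(CO)C[C@H](O)[C@@H]12
F4 | step 3 | 14,15-dioxogermacra-1(10),4,11(13)-trien-12,6α-olide (both ring alkenes ring-cis) | C=C1C(=O)O[C@@H]2/C=C(/C=O)CC/C=C(/C=O)CC[C@@H]12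
F5 | step 3 | 14,15-dihydroxygermacra-1(10),4,11(13)-trien-12,6α-olide (both ring alkenes ring-cis) | C=C1C(=O)O[C@@H]2/C=C(/CO)CC/C=C(/CO)CC[C@@H]12
F0 | step 2 | none | none
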